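**Strategy.** The route rests on cutting the five-membered lactone ring (O–C8–C7–C11–C12) at O–C8 and C11–C12, so that C12 and both oxygens come from CO2. In the key step a C11 alkenyllithium, made from a 2-bromoalkene, captures CO2, and the acrylate oxygen then displaces an anti-disposed C8 tosylate with inversion, giving the trans α-methylene lactone in one operation. Its acyclic precursor carries the C6–C7–C8 triad from (S)-5-(hydroxymethyl)butenolide (trans conjugate addition, trans enolate oxidation). A Nozaki–Hiyama–Kishi closure of the ten-membered ring at C4–C5 and a palladium-catalysed allylic transposition, which installs the C15 ester and the 4,5-olefin, finish the synthesis.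

Key step: step 11

Remark: atom labels C1–C15 follow germacrane numbering (ring C1–C10, lactone carbons C11–C13, C14 = methyl on C10, C15 = CH2O on C4); CO2 is treated as a reagent, not as a numbered compound.

Step 1
Reactants: 1 (5S)-5-(hydroxymethyl)furan-2(5H)-one
Product: 2 butenolide tosylate
Conditions: TsCl, pyridine, CH2Cl2, 0 °C
Reagents that add atoms: 4-methylbenzenesulfonyl chloride, Cc1ccc(S(=O)(=O)Cl)cc1
Why: O-sulfonylation (tosylation) of the primary alcohol under weakly basic conditions that should not racemise the butenolide; the C8 stereocentre comes from the chiral pool.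

Step 2
Reactants: 2 butenolide tosylate; 3 (1-bromoethenyl)trimethylsilane
Product: 4 trans silylvinyl lactone
Conditions: 3, Mg, THF; then CuBr·SMe2 (10 mol %), 2, THF, −78 to −40 °C
Reagents that add atoms: none
Why: Copper-catalysed conjugate addition of the alkenyl Grignard reagent to the butenolide, the nucleophile adding anti to the C8 CH2OTs group, which sets C7 (4,5-trans).

Step 3
Reactants: 4 trans silylvinyl lactone
Product: 6 bromoalkenyl lactone, via dibromosilane 5 (not isolated)
Conditions: Br2, CH2Cl2, −78 °C; then Bu4NF, THF, 0 °C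
Reagents that add atoms: bromine, BrBr
Why: Bromodesilylation of a vinylsilane (anti addition of Br2, then fluoride-induced anti elimination of the silyl group and the CH2 bromide), which leaves bromine on C11 and touches no stereocentre.

Step 4
Reactants: 6 bromoalkenyl lactone
Product: 8 silyloxy lactone, via potassium alkoxide 7 (not isolated)
Conditions: KN(SiMe3)2, THF, −78 °C; 3-phenyl-2-(phenylsulfonyl)oxaziridine; then Et3SiCl, −78 to 0 °C
Reagents that add atoms: 3-phenyl-2-(phenylsulfonyl)oxaziridine, O=S(=O)(c1ccccc1)N1OC1c1ccccc1; chlorotriethylsilane, CC[Si](Cl)(CC)CC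
Why: Enolate oxidation with an N-sulfonyloxaziridine and in situ O-silylation, the oxidant approaching the lactone enolate anti to the C7 substituent, which sets C6 (3,4-trans).

Step 5
Reactants: 8 silyloxy lactone
Product: 10 epoxy alcohol, via diol tosylate 9 (not isolated)
Conditions: LiBH4, THF, 0 °C; then K2CO3, MeOH, 0 °C
Reagents that add atoms: none
Why: Hydride reduction of the lactone followed by Williamson-type epoxide closure (3-exo-tet) of the C8 alkoxide onto the neighbouring primary tosylate, so C8 keeps its C–O bond and configuration.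

Step 6
Reactants: 10 epoxy alcohol
Product: 11 bis(silyl) epoxide
Conditions: Et3SiCl, imidazole, DMAP (cat.), DMF, 0 °C to rt
Reagents that add atoms: chlorotriethylsilane, CC[Si](Cl)(CC)CC
Why: O-silylation of the remaining hydroxyl group; any C6-to-C5 silyl-migrated isomer from step 5 converges on the same bis(triethylsilyl) ether.

Step 7
Reactants: 12 pent-3-yn-1-ol
Product: 14 (E)-iodoalkenol, via alkenylzirconocene 13 (not isolated)
Conditions: Cp2Zr(H)Cl (2.2 equiv), THF, rt to 40 °C; then I2, 0 °C
Reagents that add atoms: iodine, II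
Why: syn-Hydrozirconation of the 2-alkyne (zirconium on the methyl-bearing carbon after equilibration with excess reagent) and iodinolysis with retention should give the (E)-alkenyl iodide.

Step 8
Reactants: 14 (E)-iodoalkenol; 15 ethynyltrimethylsilane
Product: 17 iodoenyne, via triflate 16 (not isolated)
Conditions: Tf2O, 2,6-lutidine, CH2Cl2, −78 °C; then LiC≡CSiMe3 (from 15, n-BuLi), THF–DMPU, −78 to −20 °C
Reagents that add atoms: none
Why: Triflation and SN2 alkynylation of the primary triflate by the lithium acetylide at low temperature, which should suppress E2 to the diene and leave the alkenyl iodide untouched.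

Step 9
Reactants: 11 bis(silyl) epoxide; 17 iodoenyne
Product: 19 homoallylic alcohol, via alkenyllithium 18 (not isolated)
Conditions: 17, t-BuLi (2 equiv), Et2O, −78 °C; then 11, BF3·OEt2, −78 °C
Reagents that add atoms: none
Why: Iodine–lithium exchange with retention and BF3-promoted SN2 opening of the terminal epoxide at C9 by the alkenyllithium, which forms C9–C10 with the E olefin intact and C8 unchanged.

Step 10
Reactants: 19 homoallylic alcohol
Product: 20 C8 tosylate
Conditions: TsCl, Et3N, Me3N·HCl (cat.), CH2Cl2, 0 °C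
Reagents that add atoms: 4-methylbenzenesulfonyl chloride, Cc1ccc(S(=O)(=O)Cl)cc1
Why: O-sulfonylation of the hindered secondary alcohol with retention at C8, which places the leaving group anti to the C7 bromoalkenyl group.

Step 11
Reactants: 20 C8 tosylate
Product: 23 trans α-methylene lactone, via alkenyllithium 21 (not isolated), via lithium carboxylate 22 (not isolated)
Conditions: t-BuLi (2.0 equiv), THF–Et2O, −78 °C; CO2 (gas), −78 °C; then warm to rt, add DMF, 50 °C
Reagents that add atoms: carbon dioxide, O=C=O
Why: Bromine–lithium exchange gives the C11 alkenyllithium 21, which adds to CO2 to forge C11–C12 (alkenyllithium carboxylation); on warming, the lithium acrylate 22 closes the five-membered lactone by intramolecular SN2 O-alkylation at C8 (carboxylate alkylation, a lactonisation with inversion), forging O–C8. The ring closure is 5-exo-tet, the carboxylate oxygen attacking C8 anti to the departing tosylate. No new stereocentre is created: C8 is inverted, so the anti C7/C8 precursor derived from the chiral pool should give the 7,8-trans lactone with the target configuration, while C6 and C7 are untouched. The step needs exchange and carboxylation to outrun attack on the sulfonate, elimination and 3-exo-tet closure; the low temperature, the bulky non-nucleophilic t-BuLi (its second equivalent destroys t-BuBr), the immediate CO2 quench and the in-plane sp2 carbanion at C11 pointing away from C8 should secure this. The silyl ethers, the silylalkyne and the trisubstituted olefin are expected to be inert.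

Step 12
Reactants: 23 trans α-methylene lactone
Product: 24 terminal alkyne
Conditions: AgNO3 (10 mol %), acetone–H2O–CH2Cl2, rt
Reagents that add atoms: none
Why: Silver-catalysed protodesilylation of the alkynylsilane, which should spare the silyl ethers and the base-sensitive α-methylene lactone.

Step 13
Reactants: 24 terminal alkyne
Product: 26 2-iodoalkene, via iodoalkenylborane 25 (not isolated)
Conditions: 9-iodo-9-borabicyclo[3.3.1]nonane, pentane–CH2Cl2, −20 °C; then AcOH, 0 °C
Reagents that add atoms: 9-iodo-9-borabicyclo[3.3.1]nonane, IB1C2CCCC1CCC2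
Why: Regioselective syn-iodoboration of the terminal alkyne (boron on the terminal carbon, iodine on C4) and protodeboronation, a Markovnikov hydroiodination that should leave the other olefins alone.

Step 14
Reactants: 26 2-iodoalkene
Product: 27 α-silyloxy aldehyde
Conditions: (COCl)2, DMSO, CH2Cl2, −78 to −30 °C; then Et3N
Reagents that add atoms: none
Why: Swern oxidation, which converts a primary triethylsilyl ether directly into the aldehyde while the secondary silyl ether at C6 survives.

Step 15
Reactants: 27 α-silyloxy aldehyde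
Product: 28 macrocyclic allylic alcohol
Conditions: CrCl2 (8 equiv), NiCl2 (5 mol %), DMSO–THF, rt, 2 mM, slow addition
Reagents that add atoms: none
Why: Nozaki–Hiyama–Kishi macrocyclisation, the alkenylchromium species at C4 adding to the C5 aldehyde to close the ten-membered ring; both C5 epimers are usable because C5 becomes sp2 in step 20.

Step 16
Reactants: 28 macrocyclic allylic alcohol
Product: 29 allylic methyl carbonate
Conditions: ClCO2Me, pyridine, DMAP (cat.), CH2Cl2, 0 °C
Reagents that add atoms: methyl chloroformate, COC(=O)Cl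
Why: O-acylation of the only free hydroxyl group to the carbonate needed for ionisation by palladium.

Step 17
Reactants: 30 (2E)-but-2-enal
Product: 31 (2Z)-2-iodobut-2-enal
Conditions: I2, K2CO3, DMAP (20 mol %), THF–H2O, rt
Reagents that add atoms: iodine, II
Why: α-Iodination of the enal by a Baylis–Hillman-type addition–iodination–elimination sequence, which should give the Z isomer (iodine cis to methyl).

Step 18
Reactants: 31 (2Z)-2-iodobut-2-enal
Product: 32 (2Z)-2-iodobut-2-en-1-ol
Conditions: NaBH4, CeCl3·7H2O, MeOH, 0 °C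
Reagents that add atoms: none
Why: Luche 1,2-reduction of the enal with the olefin geometry retained.

Step 19
Reactants: 32 (2Z)-2-iodobut-2-en-1-ol
Product: 34 (2Z)-2-(hydroxymethyl)but-2-enoic acid, via dilithio species 33 (not isolated)
Conditions: t-BuLi (3.1 equiv), Et2O, −78 °C; CO2; then aq. HCl
Reagents that add atoms: carbon dioxide, O=C=O
Why: Iodine–lithium exchange on the lithium alkoxide with retention of geometry and carboxylation of the alkenyllithium, so the carboxyl group ends up cis to the methyl group.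

Step 20
Reactants: 29 allylic methyl carbonate; 34 (2Z)-2-(hydroxymethyl)but-2-enoic acid
Product: 35 C15 ester with C6 silyl ether
Conditions: Pd2(dba)3·CHCl3 (2.5 mol %), PPh3 (10 mol %), THF, rt
Reagents that add atoms: none
Why: Tsuji–Trost allylic substitution: ionisation of the carbonate gives a π-allyl complex over C5–C4–C15, the carboxylate attacks the unhindered C15 terminus without any acyl activation (so the Z acid should not isomerise), and reversible re-ionisation of the allylic ester should let the product settle as the linear ester with the less strained ring-cis 4,5-olefin (C3 and C6 cis).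

Step 21
Reactants: 35 C15 ester with C6 silyl ether
Product: 36 target CNP0234544.2
Conditions: HF·pyridine, pyridine, THF, 0 °C
Reagents that add atoms: none
Why: Fluoride-mediated cleavage of the secondary triethylsilyl ether under buffered conditions that the α-methylene lactone and the allylic ester should tolerate.

**Compound list**

1 | (5S)-5-(hydroxymethyl)furan-2(5H)-one | O=C1O[C@H](CO)C=C1 | starting material
2 | [(2S)-5-oxo-2,5-dihydrofuran-2-yl]methyl 4-methylbenzenesulfonate | O=C1O[C@H](COS(=O)(=O)c2ccc(C)cc2)C=C1 | intermediate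
3 | (1-bromoethenyl)trimethylsilane | C=C(Br)[Si](C)(C)C | starting material
4 | (4S,5S)-5-[(tosyloxy)methyl]-4-[1-(trimethylsilyl)ethenyl]oxolan-2-one, 4,5-trans (oxolane C4 = C7, C5 = C8) | O=C1O[C@H](COS(=O)(=O)c2ccc(C)cc2)[C@@H](C(=C)[Si](C)(C)C)C1 | intermediate
5 | 4-[1,2-dibromo-1-(trimethylsilyl)ethyl]-5-[(tosyloxy)methyl]oxolan-2-one, 4,5-trans, both epimers at the CBr carbon | O=C1O[C@H](COS(=O)(=O)c2ccc(C)cc2)[C@@H](C(Br)(CBr)[Si](C)(C)C)C1 | intermediate (not isolated)
6 | (4S,5S)-4-(1-bromoethenyl)-5-[(tosyloxy)methyl]oxolan-2-one | O=C1O[C@H](COS(=O)(=O)c2ccc(C)cc2)[C@@H](C(Br)=C)C1 | intermediate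
7 | potassium alkoxide of 4-(1-bromoethenyl)-3-hydroxy-5-[(tosyloxy)methyl]oxolan-2-one, 3,4-trans-4,5-trans | O=C1O[C@H](COS(=O)(=O)c2ccc(C)cc2)[C@@H](C(Br)=C)[C@@H]1[O-].[K+] | intermediate (not isolated)
8 | 4-(1-bromoethenyl)-5-[(tosyloxy)methyl]-3-[(triethylsilyl)oxy]oxolan-2-one, 3,4-trans-4,5-trans (oxolane C3 = C6) | O=C1O[C@H](COS(=O)(=O)c2ccc(C)cc2)[C@@H](C(Br)=C)[C@@H]1O[Si](CC)(CC)CC | intermediate
9 | 3-(1-bromoethenyl)-2,5-dihydroxy-4-[(triethylsilyl)oxy]pentyl 4-methylbenzenesulfonate (pentyl C1–C5 = C9, C8, C7, C6, C5; C8–O anti and C6–O syn to the bromoethenyl group in the zigzag chain) | OC[C@@H](O[Si](CC)(CC)CC)[C@H](C(Br)=C)[C@H](O)COS(=O)(=O)c1ccc(C)cc1 | intermediate (not isolated)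
10 | 4-bromo-3-(oxiran-2-yl)-2-[(triethylsilyl)oxy]pent-4-en-1-ol (C5–OH, C6–OSiEt3, C8/C9 epoxide; configuration as in 9) | OC[C@@H](O[Si](CC)(CC)CC)[C@H](C(Br)=C)[C@H]1CO1 | intermediate
11 | bis(triethylsilyl) ether of 4-bromo-3-(oxiran-2-yl)pent-4-ene-1,2-diol (configuration as in 10) | CC[Si](CC)(CC)OC[C@@H](O[Si](CC)(CC)CC)[C@H](C(Br)=C)[C@H]1CO1 | intermediate
12 | pent-3-yn-1-ol | CC#CCCO | starting material
13 | (E)-4-(chlorozirconocenyl)pent-3-en-1-yl zirconocene chloride alkoxide | C/C(=C\CCO[Zr](Cl)(C1C=CC=C1)C1C=CC=C1)[Zr](Cl)(C1C=CC=C1)C1C=CC=C1 | intermediate (not isolated)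
14 | (3E)-4-iodopent-3-en-1-ol | C/C(I)=C\CCO | intermediate
15 | ethynyltrimethylsilane | C#C[Si](C)(C)C | starting material
16 | (3E)-4-iodopent-3-en-1-yl trifluoromethanesulfonate | C/C(I)=C\CCOS(=O)(=O)C(F)(F)F | intermediate (not isolated)
17 | [(5E)-6-iodohept-5-en-1-yn-1-yl]trimethylsilane | C/C(I)=C\CCC#C[Si](C)(C)C | intermediate
18 | [(5Z)-6-lithiohept-5-en-1-yn-1-yl]trimethylsilane | C/C([Li])=C\CCC#C[Si](C)(C)C | intermediate (not isolated)
19 | (6E)-2-bromo-6-methyl-3-[1,2-bis(triethylsilyloxy)ethyl]-11-(trimethylsilyl)undeca-1,6-dien-10-yn-4-ol (undecane C3 = C7, C4 = C8; C8–OH anti and C6–O syn to the bromoethenyl group) | CC[Si](CC)(CC)OC[C@@H](O[Si](CC)(CC)CC)[C@H](C(Br)=C)[C@H](O)C/C(C)=C/CCC#C[Si](C)(C)C | intermediate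
20 | 4-methylbenzenesulfonate of 19 at C8 | CC[Si](CC)(CC)OC[C@@H](O[Si](CC)(CC)CC)[C@H](C(Br)=C)[C@H](OS(=O)(=O)c1ccc(C)cc1)C/C(C)=C/CCC#C[Si](C)(C)C | intermediate
21 | C11-lithio analogue of 20 (bromine replaced by lithium) | CC[Si](CC)(CC)OC[C@@H](O[Si](CC)(CC)CC)[C@H](C([Li])=C)[C@H](OS(=O)(=O)c1ccc(C)cc1)C/C(C)=C/CCC#C[Si](C)(C)C | intermediate (not isolated)
22 | lithium salt of the 2-substituted acrylic acid formed by carboxylation of 21 at C11 | CC[Si](CC)(CC)OC[C@@H](O[Si](CC)(CC)CC)[C@H](C(=C)C(=O)[O-])[C@H](OS(=O)(=O)c1ccc(C)cc1)C/C(C)=C/CCC#C[Si](C)(C)C.[Li+] | intermediate (not isolated)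
23 | 3-methylidene-4-[1,2-bis(triethylsilyloxy)ethyl]-5-[(2E)-2-methyl-7-(trimethylsilyl)hept-2-en-6-yn-1-yl]oxolan-2-one, 4,5-trans (oxolane C3 = C11, C4 = C7, C5 = C8; C6, C7, C8 as in the target) | CC[Si](CC)(CC)OC[C@@H](O[Si](CC)(CC)CC)[C@@H]1C(=C)C(=O)O[C@H]1C/C(C)=C/CCC#C[Si](C)(C)C | intermediate
24 | 3-methylidene-4-[1,2-bis(triethylsilyloxy)ethyl]-5-[(2E)-2-methylhept-2-en-6-yn-1-yl]oxolan-2-one, 4,5-trans | CC[Si](CC)(CC)OC[C@@H](O[Si](CC)(CC)CC)[C@@H]1C(=C)C(=O)O[C@H]1C/C(C)=C/CCC#C | intermediate
25 | B-[(1Z)-2-iodoalk-1-enyl]-9-borabicyclo[3.3.1]nonane adduct of 24 (boron on C15, iodine on C4) | CC[Si](CC)(CC)OC[C@@H](O[Si](CC)(CC)CC)[C@@H]1C(=C)C(=O)O[C@H]1C/C(C)=C/CC/C(I)=C/B1C2CCCC1CCC2 | intermediate (not isolated)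
26 | 5-[(2E)-6-iodo-2-methylhepta-2,6-dien-1-yl]-3-methylidene-4-[1,2-bis(triethylsilyloxy)ethyl]oxolan-2-one, 4,5-trans | CC[Si](CC)(CC)OC[C@@H](O[Si](CC)(CC)CC)[C@@H]1C(=C)C(=O)O[C@H]1C/C(C)=C/CCC(I)=C | intermediate
27 | 2-{2-[(2E)-6-iodo-2-methylhepta-2,6-dien-1-yl]-4-methylidene-5-oxooxolan-3-yl}-2-[(triethylsilyl)oxy]acetaldehyde (C5 aldehyde; C6, C7, C8 as in the target) | O=C[C@@H](O[Si](CC)(CC)CC)[C@@H]1C(=C)C(=O)O[C@H]1C/C(C)=C/CCC(I)=C | intermediate
28 | (1(10)E)-5-hydroxy-6-[(triethylsilyl)oxy]germacra-1(10),4(15),11(13)-trien-12,8-olide, both C5 epimers (C6, C7, C8 as in the target) | OC1[C@@H](O[Si](CC)(CC)CC)[C@@H]2C(=C)C(=O)O[C@H]2C/C(C)=C/CCC1=C | intermediate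
29 | 5-O-(methoxycarbonyl) derivative of 28 | COC(=O)OC1[C@@H](O[Si](CC)(CC)CC)[C@@H]2C(=C)C(=O)O[C@H]2C/C(C)=C/CCC1=C | intermediate
30 | (2E)-but-2-enal | C/C=C/C=O | starting material
31 | (2Z)-2-iodobut-2-enal | C/C=C(\I)C=O | intermediate
32 | (2Z)-2-iodobut-2-en-1-ol | C/C=C(\I)CO | intermediate
33 | lithium (2E)-2-lithiobut-2-en-1-olate | C/C=C(\[Li])CO[Li] | intermediate (not isolated)
34 | (2Z)-2-(hydroxymethyl)but-2-enoic acid | C/C=C(\C(=O)O)CO | intermediate
35 | 6-O-triethylsilyl ether of 36 | C=C1C(=O)O[C@H]2C/C(C)=C/CC/C(COC(=O)/C(=C\C)CO)=C\[C@@H](O[Si](CC)(CC)CC)[C@H]12 | intermediate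
36 | (6R,7S,8S)-6-hydroxy-15-{[(2Z)-2-(hydroxymethyl)but-2-enoyl]oxy}germacra-1(10),4,11(13)-trien-12,8-olide, 1(10)E, 4,5-olefin with C3 and C6 cis, trans-fused lactone | C=C1C(=O)O[C@H]2C/C(C)=C/CC/C(COC(=O)/C(=C\C)CO)=C\[C@@H](O)[C@H]12 | target

**Step count.** Total: 21 steps. Longest linear sequence: 16 steps (steps 1–6, 9–16, 20, 21, from compound 1).

**Steps most likely to fail**

Step 11 (key step). What may go wrong: attack of t-BuLi or of the alkenyllithium on the sulfonate, or E2 loss of the C8 tosylate towards the conjugated 8,10-diene, before the carboxylate can close the ring. The fallback sets out from alcohol 19. Mesylation (MsCl, Et3N, CH2Cl2, 0 °C) gives the C8 methanesulfonate F1, which is inert to low-valent nickel. Both bonds are then formed without any carbanion by nickel-catalysed reductive carboxylation (NiBr2(2,2'-bipyridine) 10 mol %, Mn powder, CO2 1 atm, DMA, rt, then 60 °C): the alkenylnickel species inserts CO2 and the resulting carboxylate displaces the mesylate with inversion. The fallback comes back to the route at lactone 23.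

Step 15. What may go wrong: intermolecular coupling or protodehalogenation of the alkenylchromium species outrunning closure of the ten-membered ring; the preceding iodoboration (step 13) may also erode the silyl ethers or add iodide to the lactone. The fallback sets out from alkyne 24 and avoids the alkenyl iodide altogether. Swern oxidation of the primary silyl ether gives the ynal F2. A nickel-catalysed reductive alkyne–aldehyde macrocyclisation follows (Ni(cod)2, 1,3-bis(2,6-diisopropylphenyl)imidazol-2-ylidene, PhMe2SiH, THF, high dilution); the bulky carbene ligand should direct C–C bond formation to the internal alkyne carbon C4 and give the exo-methylene dimethylphenylsilyl ether F3. PPTS in MeOH at 0 °C then removes the labile dimethylphenylsilyl group in the presence of the triethylsilyl ether, and the fallback comes back at alcohol 28.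

Step 20. What may go wrong: loss of regio- or geometric control in the capture of the π-allyl complex (branched C5 ester or ring-trans 4,5-olefin), or β-hydride elimination to a diene. The fallback sets out from alcohol 28. A rhenium-catalysed 1,3-transposition (Ph3SiOReO3, Et2O, 0 °C) through a chair-like perrhenate ester rearrangement moves the hydroxyl group to C15 and should give the primary allylic alcohol F4 with the trisubstituted ring-cis olefin. Mitsunobu esterification (PPh3, DIAD, THF, 0 °C) with the silyl-protected acid F5 (from 34: TBSCl, imidazole; then K2CO3, MeOH–H2O) gives the doubly silylated ester F6 by SN2 at the primary allylic carbon, again without acyl activation. HF·pyridine then removes both silyl groups, and the fallback comes back at the target 36.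

**Further compounds**

F1 | step 11 | methanesulfonate of 19 at C8 | CC[Si](CC)(CC)OC[C@@H](O[Si](CC)(CC)CC)[C@H](C(Br)=C)[C@H](OS(C)(=O)=O)C/C(C)=C/CCC#C[Si](C)(C)C
F2 | step 15 | 2-{2-[(2E)-2-methylhept-2-en-6-yn-1-yl]-4-methylidene-5-oxooxolan-3-yl}-2-[(triethylsilyl)oxy]acetaldehyde | O=C[C@@H](O[Si](CC)(CC)CC)[C@@H]1C(=C)C(=O)O[C@H]1C/C(C)=C/CCC#C
F3 | step 15 | 5-O-[dimethyl(phenyl)silyl] ether of 28 | C[Si](C)(OC1[C@@H](O[Si](CC)(CC)CC)[C@@H]2C(=C)C(=O)O[C@H]2C/C(C)=C/CCC1=C)c1ccccc1
F4 | step 20 | 15-hydroxy-6-[(triethylsilyl)oxy]germacra-1(10),4,11(13)-trien-12,8-olide, 4,5-olefin ring-cis | C=C1C(=O)O[C@H]2C/C(C)=C/CC/C(CO)=C\[C@@H](O[Si](CC)(CC)CC)[C@H]12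
F5 | step 20 | (2Z)-2-{[(tert-butyldimethylsilyl)oxy]methyl}but-2-enoic acid | C/C=C(\C(=O)O)CO[Si](C)(C)C(C)(C)C
F6 | step 20 | 6-O-triethylsilyl, side-chain O-tert-butyldimethylsilyl ether of 36 | C=C1C(=O)O[C@H]2C/C(C)=C/CC/C(COC(=O)/C(=C\C)CO[Si](C)(C)C(C)(C)C)=C\[C@@H](O[Si](CC)(CC)CC)[C@H]12
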